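The γ-butyrolactone (ring atoms O1, C2, C3, C4, C5) is disconnected at C3–C4. A diazoacetate placed on the tertiary C5 oxygen generates a rhodium carbene at C3 that sits 1,5 to the ether-activated C4–H bonds of a CH2OPMB group. One catalyst-controlled intramolecular C–H insertion closes the lactone, forges C3–C4 and creates the C4 carbinol centre cis to the C5 methyl. The precursor is an acyclic (R)-tertiary diazoacetate built from (S)-2-methylglycidol, which supplies C5, and an (E)-tetradec-10-enyl Grignard reagent, which supplies the side chain. C3 is finally hydroxymethylated trans to the C4 oxygen through the lactone dianion.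

Key step: step 8

Remark on the chemistry: the target is (3S,4S,5R), with the C3 CH2OH trans to the C4 OH and the C4 OH cis to the C5 methyl. (S)-2-Methylglycidol is assumed to be purchased in high enantiomeric purity, and monomeric formaldehyde is generated by cracking paraformaldehyde.

Step 1
Reactants: 1 undec-10-yn-1-ol
Product: 2 tetradec-10-yn-1-ol
Conditions: n-BuLi (2.2 equiv), THF–DMPU, −40 → 0 °C; n-PrBr, 0 °C → rt; aq NH4Cl
Reagents that add atoms: 1-bromopropane, CCCBr
Why: Acetylide alkylation: the dilithio derivative of 1 (alkoxide plus acetylide) should be C-alkylated by the primary bromide much faster than it is O-alkylated, so no hydroxyl protection is needed.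

Step 2
Reactants: 2 tetradec-10-yn-1-ol
Product: 3 (E)-tetradec-10-en-1-ol
Conditions: Na, NH3 (l), THF, −33 °C; NH4Cl quench
Reagents that add atoms: none
Why: Dissolving-metal reduction of an isolated internal alkyne passes through a vinyl radical anion and vinyl anion that adopt the trans geometry before protonation, so the E-alkene is set here.

Step 3
Reactants: 3 (E)-tetradec-10-en-1-ol
Product: 4 (E)-14-bromotetradec-4-ene
Conditions: CBr4, PPh3, CH2Cl2, 0 °C
Reagents that add atoms: carbon tetrabromide, BrC(Br)(Br)Br
Why: Appel reaction: SN2 displacement of the alkoxyphosphonium ion by bromide converts the primary alcohol into the bromide without touching the isolated E-alkene.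

Step 4
Reactants: 5 (S)-(2-methyloxiran-2-yl)methanol [(S)-2-methylglycidol]
Product: 6 (R)-2-{[(4-methoxybenzyl)oxy]methyl}-2-methyloxirane
Conditions: NaH, PMBCl, Bu4NI (cat.), THF, 0 °C → rt
Reagents that add atoms: 4-methoxybenzyl chloride, COc1ccc(CCl)cc1
Why: Williamson etherification of the primary alkoxide leaves the quaternary epoxide carbon untouched (a Payne migration here is degenerate and returns the same enantiomer); the descriptor changes from S to R only through the CIP priorities.

Step 5
Reactants: 4 (E)-14-bromotetradec-4-ene; 6 (R)-2-{[(4-methoxybenzyl)oxy]methyl}-2-methyloxirane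
Product: 8 (R,E)-1-[(4-methoxybenzyl)oxy]-2-methylheptadec-13-en-2-ol, via (E)-tetradec-10-enylmagnesium bromide 7 (not isolated)
Conditions: Mg, THF, rt → 45 °C; then CuI (copper monoiodide, 10 mol %), 6, THF, −30 → 0 °C; aq NH4Cl
Reagents that add atoms: none
Why: Copper-catalysed SN2 opening of a 2,2-disubstituted epoxide by a Grignard reagent occurs only at the unsubstituted CH2 terminus, so the C–O stereocentre of 6 becomes the tertiary carbinol (future C5) of 8 with its configuration intact.

Step 6
Reactants: 8 (R,E)-1-[(4-methoxybenzyl)oxy]-2-methylheptadec-13-en-2-ol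
Product: 9 (R,E)-1-[(4-methoxybenzyl)oxy]-2-methylheptadec-13-en-2-yl 2-bromoacetate
Conditions: BrCH2COBr, pyridine, CH2Cl2, 0 °C → rt
Reagents that add atoms: bromoacetyl bromide, BrCC(Br)=O
Why: O-Acylation with an acid bromide, reactive enough to esterify a hindered tertiary hydroxyl under mild base, should leave the PMB ether and the alkene untouched.

Step 7
Reactants: 9 (R,E)-1-[(4-methoxybenzyl)oxy]-2-methylheptadec-13-en-2-yl 2-bromoacetate
Product: 10 (R,E)-1-[(4-methoxybenzyl)oxy]-2-methylheptadec-13-en-2-yl 2-diazoacetate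
Conditions: TsNHNHTs, DBU, THF, 0 °C
Reagents that add atoms: N,N'-ditosylhydrazine, Cc1ccc(cc1)S(=O)(=O)NNS(=O)(=O)c1ccc(C)cc1
Why: Diazo ester synthesis from a bromoacetate: the ditosylhydrazine anion displaces bromide at the unhindered CH2 (SN2) and DBU then eliminates two sulfinate ions to unveil the diazo group without touching the tertiary ester.

Step 8
Reactants: 10 (R,E)-1-[(4-methoxybenzyl)oxy]-2-methylheptadec-13-en-2-yl 2-diazoacetate
Product: 11 (4S,5R)-4-[(4-methoxybenzyl)oxy]-5-methyl-5-[(E)-pentadec-11-en-1-yl]dihydrofuran-2(3H)-one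
Conditions: Rh2(5S-MEPY)4 (dirhodium tetrakis[methyl (5S)-2-oxopyrrolidine-5-carboxylate], divalent rhodium, 1 mol %), CH2Cl2, reflux, 10 added by syringe pump over 10 h
Reagents that add atoms: none
Why: Rhodium-carbene C–H insertion: the catalyst extrudes N2 from the diazoacetate to give an electrophilic carbene at C3, which inserts through a concerted three-centre, hydride-transfer-like transition state into a C4–H bond that lies 1,5 to the carbene carbon and is activated by the adjacent PMB ether oxygen. This is the established carboxamidate-catalysed conversion of 2-alkoxyalkyl diazoacetates into 4-alkoxy-γ-butyrolactones. The one ring closed is the five-membered lactone (O1, C2, C3, C4, C5), formed by 1,5-insertion, the kinetically preferred mode for ester-tethered carbenes. The new C4 stereocentre comes from the choice between the two diastereotopic C4 hydrogens; since C5 carries two groups of nearly equal size (CH3 and CH2R) the substrate imposes little bias, so the chiral carboxamidate ligands decide, and the 5S catalyst should select the pro-S hydrogen in the sense known for 2-alkoxyethyl diazoacetates, placing the C4 oxygen cis to the C5 methyl (the 5R antipode of the catalyst is the reserve if the sense proves opposite), while C5 is untouched. The step needs chemoselectivity over insertion into the unactivated chain CH2 and CH3 on C5, over oxonium ylide formation at the ether oxygen and over cyclopropanation of the remote E-alkene; the ether activation of C4–H, the 1,5-geometry, the low electrophilicity of carboxamidate carbenes and slow addition at high dilution should secure it.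

Step 9
Reactants: 11 (4S,5R)-4-[(4-methoxybenzyl)oxy]-5-methyl-5-[(E)-pentadec-11-en-1-yl]dihydrofuran-2(3H)-one
Product: 12 (4S,5R)-4-hydroxy-5-methyl-5-[(E)-pentadec-11-en-1-yl]dihydrofuran-2(3H)-one
Conditions: DDQ, CH2Cl2–pH 7 buffer, 0 °C → rt
Reagents that add atoms: none
Why: Oxidative cleavage of a p-methoxybenzyl ether: DDQ oxidises the electron-rich benzylic position to an oxocarbenium ion that water hydrolyses, while the isolated alkene, the lactone and the C4 and C5 centres should be unaffected.

Step 10
Reactants: 12 (4S,5R)-4-hydroxy-5-methyl-5-[(E)-pentadec-11-en-1-yl]dihydrofuran-2(3H)-one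
Product: 14 (3S,4S,5R)-4-hydroxy-3-(hydroxymethyl)-5-methyl-5-[(E)-pentadec-11-en-1-yl]dihydrofuran-2(3H)-one, via dilithium alkoxide-enolate of the lactone 13 (not isolated)
Conditions: LDA (2.3 equiv), THF, −78 → −40 °C; CH2O (g, from cracked paraformaldehyde), −78 °C; aq NH4Cl at −78 °C
Reagents that add atoms: formaldehyde, C=O
Why: Aldol addition of a β-hydroxy lactone dianion (Fráter–Seebach-type reaction): the C4 lithium alkoxide cannot be eliminated and shields its own face, so formaldehyde should add at C3 anti to it and set the new C3 centre trans to the C4 oxygen (3S).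

Compound list
1 | undec-10-yn-1-ol | C#CCCCCCCCCCO | starting material
2 | tetradec-10-yn-1-ol | CCCC#CCCCCCCCCCO | intermediate
3 | (E)-tetradec-10-en-1-ol | CCC/C=C/CCCCCCCCCO | intermediate
4 | (E)-14-bromotetradec-4-ene | CCC/C=C/CCCCCCCCCBr | intermediate
5 | (S)-(2-methyloxiran-2-yl)methanol [(S)-2-methylglycidol] | C[C@]1(CO)CO1 | starting material
6 | (R)-2-{[(4-methoxybenzyl)oxy]methyl}-2-methyloxirane | C[C@]1(COCc2ccc(OC)cc2)CO1 | intermediate
7 | (E)-tetradec-10-enylmagnesium bromide | CCC/C=C/CCCCCCCCC[Mg]Br | intermediate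
8 | (R,E)-1-[(4-methoxybenzyl)oxy]-2-methylheptadec-13-en-2-ol | CCC/C=C/CCCCCCCCCC[C@@](C)(O)COCc1ccc(OC)cc1 | intermediate
9 | (R,E)-1-[(4-methoxybenzyl)oxy]-2-methylheptadec-13-en-2-yl 2-bromoacetate | CCC/C=C/CCCCCCCCCC[C@@](C)(OC(=O)CBr)COCc1ccc(OC)cc1 | intermediate
10 | (R,E)-1-[(4-methoxybenzyl)oxy]-2-methylheptadec-13-en-2-yl 2-diazoacetate | CCC/C=C/CCCCCCCCCC[C@@](C)(OC(=O)C=[N+]=[N-])COCc1ccc(OC)cc1 | intermediate
11 | (4S,5R)-4-[(4-methoxybenzyl)oxy]-5-methyl-5-[(E)-pentadec-11-en-1-yl]dihydrofuran-2(3H)-one | CCC/C=C/CCCCCCCCCC[C@@]1(C)OC(=O)C[C@@H]1OCc2ccc(OC)cc2 | intermediate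
12 | (4S,5R)-4-hydroxy-5-methyl-5-[(E)-pentadec-11-en-1-yl]dihydrofuran-2(3H)-one | CCC/C=C/CCCCCCCCCC[C@@]1(C)OC(=O)C[C@@H]1O | intermediate
13 | dilithium alkoxide-enolate of lactone 12 | CCC/C=C/CCCCCCCCCC[C@@]1(C)OC(O[Li])=C[C@@H]1O[Li] | intermediate
14 | (3S,4S,5R)-4-hydroxy-3-(hydroxymethyl)-5-methyl-5-[(E)-pentadec-11-en-1-yl]dihydrofuran-2(3H)-one | CCC/C=C/CCCCCCCCCC[C@@]1(C)OC(=O)[C@@H](CO)[C@@H]1O | target

Total step count: 10. Longest linear sequence: 9 steps (steps 1, 2, 3, 5, 6, 7, 8, 9, 10).

Steps most likely to fail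

Step 8. The risk is insufficient discrimination between the two diastereotopic C4–H bonds, because the hindered tertiary ester may blunt catalyst control, together with carbene dimerisation or insertion at the chain CH2. The fallback sets out from 8 and comes back at 12. It makes the C3–C4 bond by an auxiliary-controlled intermolecular acetate aldol and then closes the ring by lactonisation. Compound 8 is silylated (TESOTf, 2,6-lutidine, CH2Cl2, −78 °C) to (R,E)-triethyl({1-[(4-methoxybenzyl)oxy]-2-methylheptadec-13-en-2-yl}oxy)silane F1. DDQ in buffered CH2Cl2 then frees the primary alcohol (R,E)-2-methyl-2-[(triethylsilyl)oxy]heptadec-13-en-1-ol F2, and DMP (Dess–Martin periodinane) oxidises it to the non-enolisable aldehyde (R,E)-2-methyl-2-[(triethylsilyl)oxy]heptadec-13-enal F3. The tin enolate of N-acetyl-4-isopropyl-1,3-thiazolidine-2-thione (enantiomer giving the (3S)-aldol; Sn(OTf)2, divalent tin, N-ethylpiperidine, CH2Cl2, −78 °C) should add to F3 to give (3S,4R,E)-3-hydroxy-1-(4-isopropyl-2-thioxothiazolidin-3-yl)-4-methyl-4-[(triethylsilyl)oxy]nonadec-15-en-1-one F4. Here the auxiliary, not C5, sets the carbinol; both antipodes of the auxiliary are available. HF·pyridine followed by imidazole in THF removes the silyl group, and the freed tertiary hydroxyl displaces the thiazolidinethione to give 12.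

Step 10. The risk is incomplete deprotonation at C3 of the lithium alkoxide, retro-aldol opening of the β-alkoxide on warming, or polymerisation of formaldehyde before the enolate captures it. The fallback sets out from 11 and comes back at 14. It replaces the dianion aldol by SN2 alkylation of the O-protected lactone enolate. Compound 11 is deprotonated (LDA, THF, −78 °C) and alkylated with 4-methoxybenzyl chloromethyl ether (COc1ccc(COCCl)cc1) anti to the C4 ether to give (3S,4S,5R)-4-[(4-methoxybenzyl)oxy]-3-{[(4-methoxybenzyl)oxy]methyl}-5-methyl-5-[(E)-pentadec-11-en-1-yl]dihydrofuran-2(3H)-one F5. Excess DDQ in wet CH2Cl2 then removes both PMB groups to give 14.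

Step 6. The risk is sluggish acylation of the hindered tertiary hydroxyl, with competing quaternisation of pyridine by the bromoacetyl group. The fallback sets out from 8 and comes back at 10. It reaches the diazoacetate by acyl-ketene trapping and diazo transfer instead. Compound 8 is heated with 2,2,6-trimethyl-4H-1,3-dioxin-4-one (xylene, 140 °C; acetylketene) to give (R,E)-1-[(4-methoxybenzyl)oxy]-2-methylheptadec-13-en-2-yl 3-oxobutanoate F6. Regitz diazo transfer (4-acetamidobenzenesulfonyl azide, Et3N, MeCN) gives (R,E)-1-[(4-methoxybenzyl)oxy]-2-methylheptadec-13-en-2-yl 2-diazo-3-oxobutanoate F7. Deacetylation with LiOH in aqueous MeCN gives 10.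

Further compounds
F1 | step 8 | (R,E)-triethyl({1-[(4-methoxybenzyl)oxy]-2-methylheptadec-13-en-2-yl}oxy)silane | CCC/C=C/CCCCCCCCCC[C@@](C)(O[Si](CC)(CC)CC)COCc1ccc(OC)cc1
F2 | step 8 | (R,E)-2-methyl-2-[(triethylsilyl)oxy]heptadec-13-en-1-ol | CCC/C=C/CCCCCCCCCC[C@@](C)(O[Si](CC)(CC)CC)CO
F3 | step 8 | (R,E)-2-methyl-2-[(triethylsilyl)oxy]heptadec-13-enal | CCC/C=C/CCCCCCCCCC[C@@](C)(O[Si](CC)(CC)CC)C=O
F4 | step 8 | (3S,4R,E)-3-hydroxy-1-(4-isopropyl-2-thioxothiazolidin-3-yl)-4-methyl-4-[(triethylsilyl)oxy]nonadec-15-en-1-one (the structure does not show the hand of the auxiliary) | CCC/C=C/CCCCCCCCCC[C@@](C)(O[Si](CC)(CC)CC)[C@@H](O)CC(=O)N1C(C(C)C)CSC1=S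
F5 | step 10 | (3S,4S,5R)-4-[(4-methoxybenzyl)oxy]-3-{[(4-methoxybenzyl)oxy]methyl}-5-methyl-5-[(E)-pentadec-11-en-1-yl]dihydrofuran-2(3H)-one | CCC/C=C/CCCCCCCCCC[C@@]1(C)OC(=O)[C@@H](COCc2ccc(OC)cc2)[C@@H]1OCc1ccc(OC)cc1
F6 | step 6 | (R,E)-1-[(4-methoxybenzyl)oxy]-2-methylheptadec-13-en-2-yl 3-oxobutanoate | CCC/C=C/CCCCCCCCCC[C@@](C)(OC(=O)CC(C)=O)COCc1ccc(OC)cc1
F7 | step 6 | (R,E)-1-[(4-methoxybenzyl)oxy]-2-methylheptadec-13-en-2-yl 2-diazo-3-oxobutanoate | CCC/C=C/CCCCCCCCCC[C@@](C)(OC(=O)C(=[N+]=[N-])C(C)=O)COCc1ccc(OC)cc1
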